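**Strategy.** Ring A, the cyclohexadienone (C1 ketone, C2 acetyl-bearing, C3 enol, C4 quaternary, C5 enol, C6 bridge-bearing), is read as a cyclised tetraketide. C2 and C4 each lie between two oxygenated ring carbons, so the ring bonds C1–C2 and C3–C4 are both Claisen retrons. One flask makes both: the dianion of an acyclic γ-methyl-γ-prenyl β-keto ester (C4–C5–C6–C1, C4 still a CH) is acetoacetylated at C4 by diketene (C2, C3 and the acetyl group), and the new β-diketone carbon C2 then closes onto ester carbon C1. This formal [4+2] annulation builds the whole dearomatised ring. Resolution, then Mannich-base coupling with prenylated phloroacetophenone (ring B), completes the target.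

Key step: step 2

Remark: the β-triketones are written in the enol form used for the target; the other enol tautomers are the same compound.
Remark: the annulation forms C4 as a racemate; the single (4R) enantiomer is secured by the resolution of step 3, and the configuration of the collected fraction would be confirmed (ECD or X-ray of a salt) before it is carried on.

Step 1
Reactants: 1 methyl 3-oxopentanoate; 2 1-bromo-3-methylbut-2-ene (prenyl bromide)
Product: 3 methyl 4,7-dimethyl-3-oxooct-6-enoate (racemic)
Conditions: LiN(i-Pr)2 (2.1 equiv), THF, −78 → 0 °C; 2 (1.0 equiv), 0 °C; 1 M HCl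
Reagents that add atoms: none
Why: γ-Alkylation of a β-keto ester dianion, in which the terminal, more basic carbanion reacts with the allylic bromide at the γ-carbon only; the new stereocenter is racemic and is erased by enolisation in step 2.

Step 2
Reactants: 3 methyl 4,7-dimethyl-3-oxooct-6-enoate; 4 diketene (4-methylideneoxetan-2-one)
Product: 6 rac-2-acetyl-3,5-dihydroxy-4-methyl-4-(3-methylbut-2-en-1-yl)cyclohexa-2,5-dien-1-one, via open-chain triketo ester 5 (not isolated)
Conditions: LiN(i-Pr)2 (2.2 equiv), THF, −78 → 0 °C; freshly distilled 4 (1.05 equiv), −78 → 0 °C; AcOH (1.0 equiv), then 60 °C; cold 1 M HCl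
Reagents that add atoms: none
Why: Double deprotonation gives the dienediolate of 3, whose terminal carbanion C4 attacks the strained lactone carbonyl of 4 (new C3–C4 bond, quaternary C4); ring opening turns the acyl donor into an enolate, so a second acylation cannot follow. After adjustment to the mono-enolate with AcOH, the β-diketone carbon C2 attacks the ester carbonyl C1 and expels methoxide (new C1–C2 bond). The closest known reaction types are the γ-acylation of β-keto ester dianions, the C-acetoacetylation of enolates by diketene and the biomimetic Claisen cyclisation of 3,5,7-triketo esters to acylphloroglucinols. The ring closes in a 6-exo-trig Dieckmann-type C-acylation, helped by the gem-disubstitution at C4. C4 is formed from a planar achiral carbanion with no element of facial control, so 6 is racemic and its configuration is fixed by the resolution of step 3. The step needs γ- over α-attack (secured by the dianion, whose α-carbon is the stabilised, less nucleophilic site) and Claisen over aldol closure (the aldol adduct cannot aromatise because C4 is quaternary and reverts, whereas the Claisen product is trapped as its strongly acidic enolate).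

Step 3
Reactants: 6 rac-2-acetyl-3,5-dihydroxy-4-methyl-4-(3-methylbut-2-en-1-yl)cyclohexa-2,5-dien-1-one
Product: 7 (4R)-2-acetyl-3,5-dihydroxy-4-methyl-4-(3-methylbut-2-en-1-yl)cyclohexa-2,5-dien-1-one
Conditions: preparative SFC, immobilised amylose tris(3,5-dimethylphenylcarbamate) phase, CO2/MeOH (0.1% HCO2H), 35 °C
Reagents that add atoms: none
Why: Resolution of a racemate by chromatography on a chiral stationary phase; C4 carries no hydrogen and has no epimerisation pathway, so the collected (4R) enantiomer is configurationally stable and supplies the only stereocenter of the target.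

Step 4
Reactants: 8 1-(2,4,6-trihydroxyphenyl)ethan-1-one; 2 1-bromo-3-methylbut-2-ene
Product: 9 1-[2,4,6-trihydroxy-3-(3-methylbut-2-en-1-yl)phenyl]ethan-1-one
Conditions: KOH (1.0 equiv), H2O, 0 °C; 2 (0.9 equiv), 0 °C → rt
Reagents that add atoms: none
Why: C-Alkylation of the ambident phloroglucinol phenolate (Friedel–Crafts-type C-prenylation), in which water solvates the oxygen and favours carbon attack and the sub-stoichiometric bromide limits a second prenylation; no stereocenter is formed.

Step 5
Reactants: 9 1-[2,4,6-trihydroxy-3-(3-methylbut-2-en-1-yl)phenyl]ethan-1-one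
Product: 10 1-{3-[(dimethylamino)methyl]-2,4,6-trihydroxy-5-(3-methylbut-2-en-1-yl)phenyl}ethan-1-one
Conditions: CH2O (37% aq., 1.1 equiv), Me2NH (40% aq., 2 equiv), EtOH, 0 °C → rt
Reagents that add atoms: formaldehyde C=O; dimethylamine CNC
Why: Mannich reaction at the single free aromatic position of 9, with excess amine keeping the benzylic carbon capped as the amine so that the symmetrical methylene-bis dimer is suppressed.

Step 6
Reactants: 7 (4R)-2-acetyl-3,5-dihydroxy-4-methyl-4-(3-methylbut-2-en-1-yl)cyclohexa-2,5-dien-1-one; 10 1-{3-[(dimethylamino)methyl]-2,4,6-trihydroxy-5-(3-methylbut-2-en-1-yl)phenyl}ethan-1-one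
Product: 11 (4R)-2-acetyl-6-{[3-acetyl-2,4,6-trihydroxy-5-(3-methylbut-2-en-1-yl)phenyl]methyl}-3,5-dihydroxy-4-methyl-4-(3-methylbut-2-en-1-yl)cyclohexa-2,5-dien-1-one
Conditions: 7 (1.0 equiv), 10 (1.2 equiv), 1,4-dioxane, 80 °C, N2 stream
Reagents that add atoms: none
Why: The acidic triketone 7 protonates the Mannich base, thermal loss of dimethylamine gives an ortho-quinone methide of ring B, and Michael addition of C6 (the only C–H nucleophilic carbon of 7) forms the methylene bridge, while the quaternary C4 is untouched and keeps its (R) configuration.

**Compound list**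
1 | methyl 3-oxopentanoate | CCC(=O)CC(=O)OC | starting material
2 | 1-bromo-3-methylbut-2-ene (prenyl bromide) | CC(C)=CCBr | starting material
3 | methyl 4,7-dimethyl-3-oxooct-6-enoate (racemic) | COC(=O)CC(=O)C(C)CC=C(C)C | intermediate
4 | diketene (4-methylideneoxetan-2-one) | C=C1CC(=O)O1 | starting material
5 | methyl 4-methyl-4-(3-methylbut-2-en-1-yl)-3,5,7-trioxooctanoate (racemic, present as its lithium enolate, not isolated) | COC(=O)CC(=O)C(C)(CC=C(C)C)C(=O)CC(C)=O | intermediate
6 | rac-2-acetyl-3,5-dihydroxy-4-methyl-4-(3-methylbut-2-en-1-yl)cyclohexa-2,5-dien-1-one | CC(=O)C1=C(O)C(C)(CC=C(C)C)C(O)=CC1=O | intermediate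
7 | (4R)-2-acetyl-3,5-dihydroxy-4-methyl-4-(3-methylbut-2-en-1-yl)cyclohexa-2,5-dien-1-one | CC(=O)C1=C(O)[C@](C)(CC=C(C)C)C(O)=CC1=O | intermediate
8 | 1-(2,4,6-trihydroxyphenyl)ethan-1-one (phloroacetophenone) | CC(=O)c1c(O)cc(O)cc1O | starting material
9 | 1-[2,4,6-trihydroxy-3-(3-methylbut-2-en-1-yl)phenyl]ethan-1-one | CC(=O)c1c(O)cc(O)c(CC=C(C)C)c1O | intermediate
10 | 1-{3-[(dimethylamino)methyl]-2,4,6-trihydroxy-5-(3-methylbut-2-en-1-yl)phenyl}ethan-1-one | CC(=O)c1c(O)c(CC=C(C)C)c(O)c(CN(C)C)c1O | intermediate
11 | (4R)-2-acetyl-6-{[3-acetyl-2,4,6-trihydroxy-5-(3-methylbut-2-en-1-yl)phenyl]methyl}-3,5-dihydroxy-4-methyl-4-(3-methylbut-2-en-1-yl)cyclohexa-2,5-dien-1-one | CC(=O)C1=C(O)[C@](C)(CC=C(C)C)C(O)=C(Cc2c(O)c(CC=C(C)C)c(O)c(C(C)=O)c2O)C1=O | target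

**Count.** Total steps: 6. Longest linear sequence: 4 steps (1, 2, 3, 6); ring B is made in steps 4 and 5 and joins in step 6.

**Steps most likely to fail**

Step 2. The hindered tertiary carbanion may attack 4 too slowly, so that proton transfer from 4 quenches it, or the open-chain enolate may fail to close and be cleaved at its non-enolisable 1,3-diketone by released methoxide. The fallback sets out from 1 and 4 and comes back at 6. The same one-flask acetoacetylation and Claisen closure is run one stage earlier, on the dianion of 1, whose γ-carbanion is secondary and unhindered. Methyl 4-methyl-3,5,7-trioxooctanoate F1 (not isolated) is closed with Mg(OMe)2 in MeOH at reflux, chelation favouring Claisen over aldol closure, to 1-(2,4,6-trihydroxy-3-methylphenyl)ethan-1-one F2. Both ring bonds are still made in one flask. The quaternary carbon is then made by alkylative dearomatisation of F2 at its methyl-bearing carbon with 2 (NaOMe, MeOH, 0 °C); the aromatic isomer prenylated at the free position is removed by chromatography, which gives 6.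

Step 6. Retro-Mannich exchange may scramble the bridge carbon into symmetrical methylene-bis dimers, or the quinone methide of ring B may oligomerise before 7 traps it. The fallback sets out from 7 and 9 and comes back at 11, with the polarity reversed. Compound 7 is aminomethylated at C6 (CH2O, Me2NH, EtOH, 0 °C) to (4R)-2-acetyl-6-[(dimethylamino)methyl]-3,5-dihydroxy-4-methyl-4-(3-methylbut-2-en-1-yl)cyclohexa-2,5-dien-1-one F3. Warming F3 with 9 (1.5 equiv) in 1,4-dioxane releases the 6-methylidene trione of ring A, which the free aromatic position of the electron-rich phenol 9 captures by conjugate addition to give 11.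

Step 3. Interconverting enol tautomers may broaden the peaks, and the strongly acidic triketone may load poorly on the chiral phase, so that the separation stays incomplete. The fallback sets out from 6 and comes back at 7 by classical resolution. Compound 6 is treated with 1-phenylethylamine (0.5 equiv, whichever enantiomer crystallises with 7) in EtOAc, and the less soluble diastereomeric salt, the 1-phenylethylammonium enolate of the (4R)-acid F4, is recrystallised to constant rotation and cleaved with cold dilute HCl to give 7.

**Further compounds**
F1 | step 2 | methyl 4-methyl-3,5,7-trioxooctanoate (not isolated) | COC(=O)CC(=O)C(C)C(=O)CC(C)=O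
F2 | step 2 | 1-(2,4,6-trihydroxy-3-methylphenyl)ethan-1-one | CC(=O)c1c(O)cc(O)c(C)c1O
F3 | step 6 | (4R)-2-acetyl-6-[(dimethylamino)methyl]-3,5-dihydroxy-4-methyl-4-(3-methylbut-2-en-1-yl)cyclohexa-2,5-dien-1-one | CC(=O)C1=C(O)[C@](C)(CC=C(C)C)C(O)=C(CN(C)C)C1=O
F4 | step 3 | 1-phenylethylammonium enolate of (4R)-2-acetyl-3,5-dihydroxy-4-methyl-4-(3-methylbut-2-en-1-yl)cyclohexa-2,5-dien-1-one (amine stereochemistry not shown) | CC(=O)C1=C([O-])[C@](C)(CC=C(C)C)C(O)=CC1=O.CC([NH3+])c1ccccc1
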